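**Assumption:** the SMILES is read as the (3R)-isoflavan, (3R)-3-[3,4-dihydroxy-2-methoxy-5-(2-methylbut-3-en-2-yl)phenyl]chroman-7-ol. The sense of induction in step 7 cannot be predicted, so the ligand antipode that gives (3R) is fixed in a first small run.

**Retrosynthetic overview**
1. Target ⇐ removal of two MOM groups ⇐ aromatic Claisen rearrangement of a 4'-O-prenyl ether, which places the 1,1-dimethylallyl group at C5' last.
2. Key disconnection: the C3–C1' bond and the C3 stereocentre are made together by an enantioselective reductive Heck hydroarylation of an intact 2H-chromene with the ring B aryl iodide. No isoflavone or isoflavene reduction and no auxiliary alkylation is used.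
3. Ring C is closed first, onto the bought ring A, by a Schweizer oxa-Michael/Wittig annulation of a salicylaldehyde.
4. Ring B is bought as o-vanillin; its aldehyde becomes the 4'-oxygen (Dakin), and the iodide is placed by directed ortho-metalation.
5. Order: ring C on ring A → coupling to ring B (sets C3) → prenylation → Claisen → deprotection.

**Route**

Step 1
Reactants: 1 2,4-dihydroxybenzaldehyde
Product: 2 2-hydroxy-4-(methoxymethoxy)benzaldehyde
Conditions: MOMCl (1.05 equiv), K2CO3, acetone, 0 °C to rt
Reagents that add atoms: chloromethyl methyl ether, COCCl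
Why: Williamson-type MOM protection goes selectively to the 4-OH because the 2-OH is held in a hydrogen bond to the aldehyde and is the less acidic and less nucleophilic one.

Step 2
Reactants: 2 2-hydroxy-4-(methoxymethoxy)benzaldehyde; 3 vinyltriphenylphosphonium bromide
Product: 6 7-(methoxymethoxy)-2H-chromene, via sodium phenoxide 4 (not isolated), via phosphonium ylide 5 (not isolated)
Conditions: NaH, THF, 0 °C; then 3, THF/DMF, 65 °C
Reagents that add atoms: none
Why: Schweizer reaction, in which the phenoxide adds oxa-Michael fashion to the vinylphosphonium salt and the resulting ylide closes ring C on the ortho aldehyde by intramolecular Wittig olefination, giving the C3=C4 alkene needed for step 7.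

Step 3
Reactants: 7 2-hydroxy-3-methoxybenzaldehyde (o-vanillin)
Product: 8 3-methoxy-2-(methoxymethoxy)benzaldehyde
Conditions: MOMCl, K2CO3, DMF, rt
Reagents that add atoms: chloromethyl methyl ether, COCCl
Why: Williamson-type MOM protection of the only phenol, chosen because an acetal cannot migrate between neighbouring catechol oxygens later and tolerates peracid, alkyllithium, palladium and heat.

Step 4
Reactants: 8 3-methoxy-2-(methoxymethoxy)benzaldehyde
Product: 10 3-methoxy-2-(methoxymethoxy)phenol, via aryl formate 9 (not isolated)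
Conditions: mCPBA, CH2Cl2, 0 °C to rt; then K2CO3 (0.2 equiv), MeOH, rt
Reagents that add atoms: meta-chloroperoxybenzoic acid, O=C(OO)c1cccc(Cl)c1
Why: Dakin-type Baeyer–Villiger oxidation, in which the electron-rich ortho-alkoxyaryl group migrates to give the formate and mild methanolysis frees the phenol, so the future 4'-oxygen arrives already differentiated from the MOM-protected 3'-oxygen.

Step 5
Reactants: 10 3-methoxy-2-(methoxymethoxy)phenol
Product: 11 [3-methoxy-2-(methoxymethoxy)phenoxy]triisopropylsilane
Conditions: TIPSCl, imidazole, DMF, rt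
Reagents that add atoms: chlorotriisopropylsilane, CC(C)[Si](Cl)(C(C)C)C(C)C
Why: Standard silyl ether formation; the bulky TIPS group survives alkyllithium and palladium and shields its own ortho position in the next step.

Step 6
Reactants: 11 [3-methoxy-2-(methoxymethoxy)phenoxy]triisopropylsilane
Product: 13 [4-iodo-3-methoxy-2-(methoxymethoxy)phenoxy]triisopropylsilane, via aryllithium 12 (not isolated)
Conditions: s-BuLi, TMEDA, THF, −78 to −40 °C; then I2, THF, −78 °C to rt
Reagents that add atoms: iodine, II
Why: Directed ortho-metalation, in which the methoxy group directs lithiation to its only free ortho position while the bulky, poorly coordinating OTIPS group blocks the other side, followed by iodinolysis of the aryllithium.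

Step 7
Reactants: 6 7-(methoxymethoxy)-2H-chromene (1.5 equiv); 13 [4-iodo-3-methoxy-2-(methoxymethoxy)phenoxy]triisopropylsilane
Product: 14 (3R)-7-(methoxymethoxy)-3-[2-methoxy-3-(methoxymethoxy)-4-(triisopropylsilyloxy)phenyl]chromane
Conditions: Pd(OAc)2 (5 mol%), (R)-BINAP (6 mol%; antipode fixed by first run), HCO2Na (3 equiv), DMF/ethylene glycol 9:1, 60 °C, Ar
Reagents that add atoms: none
Why: Proposed new method: zerovalent palladium inserts into the C–I bond of 13, the aryl–palladium species adds syn across the styrenyl C3=C4 bond of 6 with aryl to C3 and palladium to benzylic C4 (the regiochemistry known from the Heck oxyarylation of 2H-chromenes with 2-iodophenols to pterocarpans), the ring leaves no syn β-hydrogen so the benzylpalladium is captured by formate (decarboxylation, then C–H reductive elimination), and the C3 stereocentre is set in the insertion step by face discrimination from the chelating chiral bisphosphine, helped by the hydrogen-bond-donor cosolvent that favours iodide dissociation; the closest known reaction types are the racemic reductive Heck hydroarylation of cyclic alkenes and the enantioselective reductive Heck hydroarylation of norbornenes and enones.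

Step 8
Reactants: 14 (3R)-7-(methoxymethoxy)-3-[2-methoxy-3-(methoxymethoxy)-4-(triisopropylsilyloxy)phenyl]chromane; 15 1-bromo-3-methylbut-2-ene (prenyl bromide)
Product: 17 (3R)-7-(methoxymethoxy)-3-[2-methoxy-3-(methoxymethoxy)-4-(3-methylbut-2-enyloxy)phenyl]chromane, via cesium phenoxide 16 (not isolated)
Conditions: CsF (3 equiv), 15 (1.5 equiv), DMF, rt to 40 °C
Reagents that add atoms: none
Why: One-pot fluoride desilylation and Williamson etherification, in which only the 4'-oxygen is freed and prenylated because the other two phenolic oxygens are MOM acetals.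

Step 9
Reactants: 17 (3R)-7-(methoxymethoxy)-3-[2-methoxy-3-(methoxymethoxy)-4-(3-methylbut-2-enyloxy)phenyl]chromane
Product: 18 3-methoxy-2-(methoxymethoxy)-4-[(3R)-7-(methoxymethoxy)chroman-3-yl]-6-(2-methylbut-3-en-2-yl)phenol
Conditions: PhNEt2, 190 °C, sealed tube, Ar, 2 h
Reagents that add atoms: none
Why: Aromatic Claisen rearrangement, a [3,3]-sigmatropic shift that can only end at C5' because the other ortho carbon carries OMOM and the para carbon carries the chromanyl group, giving the 1,1-dimethylallyl phenol after rearomatisation without touching C3.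

Step 10
Reactants: 18 3-methoxy-2-(methoxymethoxy)-4-[(3R)-7-(methoxymethoxy)chroman-3-yl]-6-(2-methylbut-3-en-2-yl)phenol
Product: 19 (3R)-3-[3,4-dihydroxy-2-methoxy-5-(2-methylbut-3-en-2-yl)phenyl]chroman-7-ol
Conditions: HCl (1.25 M in MeOH), degassed, 40 °C
Reagents that add atoms: none
Why: Acid-catalysed transacetalisation of both MOM acetals to methanol runs under conditions too mild to protonate the monosubstituted alkene or to ionise C3, so the reverse-prenyl group and the (R) centre survive; air is excluded because the product is a catechol.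

**Compound list**
1 | 2,4-dihydroxybenzaldehyde | O=Cc1ccc(O)cc1O | starting material
2 | 2-hydroxy-4-(methoxymethoxy)benzaldehyde | COCOc1ccc(C=O)c(O)c1 | intermediate
3 | vinyltriphenylphosphonium bromide | C=C[P+](c1ccccc1)(c1ccccc1)c1ccccc1.[Br-] | starting material
4 | sodium 2-formyl-5-(methoxymethoxy)phenolate | COCOc1ccc(C=O)c([O-])c1.[Na+] | intermediate (not isolated)
5 | 4-(methoxymethoxy)-2-[2-(triphenylphosphoranylidene)ethoxy]benzaldehyde | COCOc1ccc(C=O)c(OCC=P(c2ccccc2)(c2ccccc2)c2ccccc2)c1 | intermediate (not isolated)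
6 | 7-(methoxymethoxy)-2H-chromene | COCOc1ccc2C=CCOc2c1 | intermediate
7 | 2-hydroxy-3-methoxybenzaldehyde (o-vanillin) | COc1cccc(C=O)c1O | starting material
8 | 3-methoxy-2-(methoxymethoxy)benzaldehyde | COCOc1c(OC)cccc1C=O | intermediate
9 | 3-methoxy-2-(methoxymethoxy)phenyl formate | COCOc1c(OC)cccc1OC=O | intermediate (not isolated)
10 | 3-methoxy-2-(methoxymethoxy)phenol | COCOc1c(OC)cccc1O | intermediate
11 | [3-methoxy-2-(methoxymethoxy)phenoxy]triisopropylsilane | COCOc1c(OC)cccc1O[Si](C(C)C)(C(C)C)C(C)C | intermediate
12 | [2-methoxy-3-(methoxymethoxy)-4-(triisopropylsilyloxy)phenyl]lithium | COCOc1c(OC)c([Li])ccc1O[Si](C(C)C)(C(C)C)C(C)C | intermediate (not isolated)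
13 | [4-iodo-3-methoxy-2-(methoxymethoxy)phenoxy]triisopropylsilane | COCOc1c(OC)c(I)ccc1O[Si](C(C)C)(C(C)C)C(C)C | intermediate
14 | (3R)-7-(methoxymethoxy)-3-[2-methoxy-3-(methoxymethoxy)-4-(triisopropylsilyloxy)phenyl]chromane | COc1c([C@@H]2COc3cc(OCOC)ccc3C2)ccc(O[Si](C(C)C)(C(C)C)C(C)C)c1OCOC | intermediate
15 | 1-bromo-3-methylbut-2-ene (prenyl bromide) | CC(C)=CCBr | starting material
16 | cesium 3-methoxy-2-(methoxymethoxy)-4-[(3R)-7-(methoxymethoxy)chroman-3-yl]phenolate | COc1c([C@@H]2COc3cc(OCOC)ccc3C2)ccc([O-])c1OCOC.[Cs+] | intermediate (not isolated)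
17 | (3R)-7-(methoxymethoxy)-3-[2-methoxy-3-(methoxymethoxy)-4-(3-methylbut-2-enyloxy)phenyl]chromane | COc1c([C@@H]2COc3cc(OCOC)ccc3C2)ccc(OCC=C(C)C)c1OCOC | intermediate
18 | 3-methoxy-2-(methoxymethoxy)-4-[(3R)-7-(methoxymethoxy)chroman-3-yl]-6-(2-methylbut-3-en-2-yl)phenol | COc1c([C@@H]2COc3cc(OCOC)ccc3C2)cc(C(C)(C)C=C)c(O)c1OCOC | intermediate
19 | (3R)-3-[3,4-dihydroxy-2-methoxy-5-(2-methylbut-3-en-2-yl)phenyl]chroman-7-ol | C=CC(C)(C)c1cc([C@@H]2COc3cc(O)ccc3C2)c(OC)c(O)c1O | target

**Totals**
Total step count: 10. Longest linear sequence: 8 steps (7 to 19, steps 3 to 10); the ring A/C branch (1 to 6) is 2 steps.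

**Steps most likely to fail, with fallbacks**

Step 7 (yield and enantioselectivity of an unprecedented intermolecular asymmetric reductive Heck reaction). The fallback sets out from 6 and 13 and comes back at 14; it gives up the asymmetric C–C bond formation and sets C3 by asymmetric hydrogenation. Compound 6 is treated with Br2 (CH2Cl2, −78 °C) to give trans-3,4-dibromo-7-(methoxymethoxy)chromane F1 (racemic, not purified). DBU in the same flask removes HBr by loss of the readily ionised benzylic bromide and then H3, giving 3-bromo-7-(methoxymethoxy)-2H-chromene F2. Compound 13 is converted by Miyaura borylation (B2pin2, PdCl2(dppf), KOAc, dioxane, 80 °C) into 2-[2-methoxy-3-(methoxymethoxy)-4-(triisopropylsilyloxy)phenyl]-4,4,5,5-tetramethyl-1,3,2-dioxaborolane F3. Suzuki–Miyaura coupling of F2 and F3 (Pd(PPh3)4, K3PO4, dioxane/H2O, 80 °C) gives 7-(methoxymethoxy)-3-[2-methoxy-3-(methoxymethoxy)-4-(triisopropylsilyloxy)phenyl]-2H-chromene F4. Hydrogenation of its trisubstituted styrenyl alkene with a cationic iridium P,N catalyst ([Ir(cod)(tBu-PHOX)][B(3,5-(CF3)2C6H3)4], antipode chosen for (3R), H2 50 bar, CH2Cl2, rt) gives 14.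

Step 9 (abnormal Claisen products or loss of the prenyl group at 190 °C). The fallback sets out from 14 and comes back at 18; it installs the reverse-prenyl group by cross-coupling instead of a sigmatropic shift. TBAF (THF, 0 °C) frees 3-methoxy-2-(methoxymethoxy)-4-[(3R)-7-(methoxymethoxy)chroman-3-yl]phenol F5. NBS with catalytic iPr2NH (CH2Cl2, −78 °C) brominates the only free ortho position of that phenol to give 6-bromo-3-methoxy-2-(methoxymethoxy)-4-[(3R)-7-(methoxymethoxy)chroman-3-yl]phenol F6. A γ-selective Suzuki–Miyaura coupling of F6 with 3-methylbut-2-enylboronic acid pinacol ester (Pd(OAc)2, bulky dialkylbiarylphosphine selected for branched selectivity, K3PO4, THF/H2O, 40 °C) gives 18 directly.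

Step 6 (lithiation at the wrong ring position, or slow lithiation). The fallback sets out from 10 and comes back at 13; it replaces directed metalation by electrophilic substitution steered by the free phenol. Compound 10 is iodinated para to the hydroxyl with BnNMe3·ICl2 and NaHCO3 (CH2Cl2/MeOH, rt) to give 4-iodo-3-methoxy-2-(methoxymethoxy)phenol F7, which is separated from any 6-iodo isomer. Silylation of F7 (TIPSCl, imidazole, DMF) gives 13.

**Further compounds**
F1 | step 7 | trans-3,4-dibromo-7-(methoxymethoxy)chromane (racemic, one enantiomer drawn) | COCOc1ccc2c(c1)OC[C@H](Br)[C@H]2Br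
F2 | step 7 | 3-bromo-7-(methoxymethoxy)-2H-chromene | COCOc1ccc2C=C(Br)COc2c1
F3 | step 7 | 2-[2-methoxy-3-(methoxymethoxy)-4-(triisopropylsilyloxy)phenyl]-4,4,5,5-tetramethyl-1,3,2-dioxaborolane | COCOc1c(OC)c(B2OC(C)(C)C(C)(C)O2)ccc1O[Si](C(C)C)(C(C)C)C(C)C
F4 | step 7 | 7-(methoxymethoxy)-3-[2-methoxy-3-(methoxymethoxy)-4-(triisopropylsilyloxy)phenyl]-2H-chromene | COc1c(C2=Cc3ccc(OCOC)cc3OC2)ccc(O[Si](C(C)C)(C(C)C)C(C)C)c1OCOC
F5 | step 9 | 3-methoxy-2-(methoxymethoxy)-4-[(3R)-7-(methoxymethoxy)chroman-3-yl]phenol | COc1c([C@@H]2COc3cc(OCOC)ccc3C2)ccc(O)c1OCOC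
F6 | step 9 | 6-bromo-3-methoxy-2-(methoxymethoxy)-4-[(3R)-7-(methoxymethoxy)chroman-3-yl]phenol | COc1c([C@@H]2COc3cc(OCOC)ccc3C2)cc(Br)c(O)c1OCOC
F7 | step 6 | 4-iodo-3-methoxy-2-(methoxymethoxy)phenol | COCOc1c(OC)c(I)ccc1O
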